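Target numbering used throughout: bicyclo[3.2.1]oct-3-ene-2,8-dione with C2=O, C3=C4 (styryl on C4), bridgeheads C1/C5, C6 (3,5-dihydroxyphenyl), C7 (4-hydroxyphenyl), C8=O; all phenols are carried as benzyl ethers.
Retrosynthesis: cut C3=C4 (intramolecular Wittig) and C1–C2 (C-acylation) to excise the C2–C3 two-carbon unit, then cut C6–C7 (Nazarov electrocyclisation), then the three C=C bonds of the open-chain trienedione (Knoevenagel, double aldol) back to acetylacetone, two 4-(benzyloxy)benzaldehydes and one 3,5-bis(benzyloxy)benzaldehyde.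
Enabling feature: in the five-membered ring C1–C7–C6–C5–C8 the C8 ketone has both β-carbons (C6, C7) aryl-substituted and trans, the retron of a conrotatory 4π closure of a cross-conjugated dienone; C5 carries C4 at the acyl oxidation level and the C4 styryl arm is identical with the C7 arm, so the precursor is a symmetric 4-arylidene-1,7-diarylhepta-1,6-diene-3,5-dione in which either arm can close.
Forward: chain assembly (steps 1–2), cyclopentanone ring by hydride-interrupted Nazarov cyclisation (step 3), six-membered enone ring by two-carbon insertion between C1 and C4 (steps 4–5), debenzylation (step 6).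
Stereochemistry: C6/C7 trans from conrotation of the (E,E)-termini, absolute sense from a chiral scandium Lewis acid; C1/C5 from the bridging itself (only a cis bridge can close), on the face anti to the C6 aryl group.

Key step: step 3

Remark: the 1,3-diketones 3, 7 and 9–11 are keto–enol mixtures whose α-carbons epimerise freely; each is named and drawn as one diketo form (7 all-trans, 9–11 as the 2,5-cis form that cyclises).

Step 1
Reactants: 1 4-(benzyloxy)benzaldehyde (2 equiv); 2 pentane-2,4-dione
Product: 3 (1E,6E)-1,7-bis[4-(benzyloxy)phenyl]hepta-1,6-diene-3,5-dione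
Conditions: B2O3 (0.7 equiv), B(OnBu)3 (2 equiv), nBuNH2 (0.2 equiv), EtOAc, 80 °C; then 0.5 M HCl, 60 °C
Reagents that add atoms: none
Why: Boron-templated double aldol condensation (Claisen–Schmidt type), in which the boron chelate of the enolised dione masks C3 and activates both methyl groups, and dehydration gives the conjugated (E,E)-dienedione as the thermodynamic alkene isomer.

Step 2
Reactants: 3 (1E,6E)-1,7-bis[4-(benzyloxy)phenyl]hepta-1,6-diene-3,5-dione; 4 3,5-bis(benzyloxy)benzaldehyde
Product: 5 (1E,6E)-4-{[3,5-bis(benzyloxy)phenyl]methylidene}-1,7-bis[4-(benzyloxy)phenyl]hepta-1,6-diene-3,5-dione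
Conditions: piperidine (0.2 equiv), AcOH (0.2 equiv), toluene, 4 Å MS, 80 °C
Reagents that add atoms: none
Why: Knoevenagel condensation of the C4 methylene between the two carbonyl groups with the aldehyde, and because the two acyl groups on the new trisubstituted alkene are identical only one alkene isomer can form.

Step 3
Reactants: 5 (1E,6E)-4-{[3,5-bis(benzyloxy)phenyl]methylidene}-1,7-bis[4-(benzyloxy)phenyl]hepta-1,6-diene-3,5-dione
Product: 7 (2R,3S,4R)-2-[(2E)-3-[4-(benzyloxy)phenyl]prop-2-enoyl]-3-[3,5-bis(benzyloxy)phenyl]-4-[4-(benzyloxy)phenyl]cyclopentan-1-one, via triethylsilyl enol ether 6 (not isolated)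
Conditions: Sc(OTf)3 (20 mol%), Ph-pybox (2,6-bis(4-phenyl-4,5-dihydro-1,3-oxazol-2-yl)pyridine, 24 mol%; whichever enantiomer gives 7), Et3SiH (4 equiv), 4 Å MS, CH2Cl2, −40 → 0 °C; then 1 M HCl, THF, rt
Reagents that add atoms: none
Why: Proposed new method: two-point binding of the 1,3-dione of 5 to the chiral scandium Lewis acid generates a pentadienyl cation that undergoes thermal conrotatory 4π electrocyclisation, closing the cyclopentanone ring by the bond between the two aryl-bearing carbons, and the polarised oxyallyl cation (enolate end held as the scandium 1,3-diketonate, cationic end at the unsubstituted ring carbon C5) is then reduced by hydride transfer from Et3SiH before it can lose a proton. The closest known reaction types are the Nazarov cyclisation interrupted by silane hydride transfer (reductive Nazarov reaction, known with stoichiometric achiral Lewis acids) and the chiral-Lewis-acid-catalysed Nazarov cyclisation of alkylidene 1,3-dicarbonyl dienones; their combination is new. The five-membered ring closes in the 4π-conrotatory mode, the only closure open to the U-shaped cation. Conrotation of the (E,E)-configured termini sets C3 and C4 trans by orbital symmetry, the sense of rotation and hence the absolute configuration is set by the C2-symmetric pybox pocket around the chelate (the ligand antipode that furnishes the required sense is taken), and C2 settles trans to the C3 aryl group by enolisation. The step needs hydride capture to beat elimination to the cyclopentenone, which would erase the C4 stereocentre, and this is secured by the second acyl group, which localises the charge on an unhindered secondary terminus, together with excess silane and low temperature; the silane is too weak a hydride donor to reduce the alkylidene dione or the enones directly, and the product is shielded as its silyl enol ether. Because the two cinnamoyl arms of 5 are identical, closure through either carbonyl gives the same constitution.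

Step 4
Reactants: 7 (2R,3S,4R)-2-[(2E)-3-[4-(benzyloxy)phenyl]prop-2-enoyl]-3-[3,5-bis(benzyloxy)phenyl]-4-[4-(benzyloxy)phenyl]cyclopentan-1-one
Product: 9 (2S,3S,4S,5S)-2-[(2E)-3-[4-(benzyloxy)phenyl]prop-2-enoyl]-3-[3,5-bis(benzyloxy)phenyl]-4-[4-(benzyloxy)phenyl]-5-(2-chloroacetyl)cyclopentan-1-one, via bis(trimethylsilyl) dienol ether 8 (not isolated)
Conditions: TMSOTf (2.4 equiv), Et3N (3 equiv), CH2Cl2, 0 °C; pentane trituration; ClCH2COCl (1.2 equiv), CH2Cl2, −78 °C → rt; then dilute aq HCl
Reagents that add atoms: chloroacetyl chloride, ClCC(Cl)=O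
Why: Soft enolisation to the 1,3-bis(silyloxy)diene followed by vinylogous Mukaiyama-type C-acylation at its terminal carbon (C5) puts the chloroacetyl group on the ring carbon next to the 4-(benzyloxy)phenyl-bearing carbon without strong base and without touching C2.

Step 5
Reactants: 9 (2S,3S,4S,5S)-2-[(2E)-3-[4-(benzyloxy)phenyl]prop-2-enoyl]-3-[3,5-bis(benzyloxy)phenyl]-4-[4-(benzyloxy)phenyl]-5-(2-chloroacetyl)cyclopentan-1-one
Product: 12 (1R,5S,6S,7S)-6-[3,5-bis(benzyloxy)phenyl]-7-[4-(benzyloxy)phenyl]-4-{(E)-2-[4-(benzyloxy)phenyl]ethenyl}bicyclo[3.2.1]oct-3-ene-2,8-dione, via phosphonium chloride 10 (not isolated), via acyl ylide 11 (not isolated)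
Conditions: PPh3 (1.1 equiv), NaI (10 mol%), MeCN–toluene, 60 °C; then K2CO3 (1.0 equiv), toluene, 100 °C, high dilution
Reagents that add atoms: none
Why: Phosphonium salt formation and deprotonation of the keto-phosphonium methylene, the most acidic site of the molecule, give a stabilised ylide whose intramolecular Wittig reaction with the cinnamoyl carbonyl closes the six-membered ring irreversibly from the 2,5-cis diketo tautomer, fixing both bridgeheads with the bridge on the face anti to the 3,5-bis(benzyloxy)phenyl group because closure on the other face would press that aryl group, then endo, against the styryl-bearing carbon.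

Step 6
Reactants: 12 (1R,5S,6S,7S)-6-[3,5-bis(benzyloxy)phenyl]-7-[4-(benzyloxy)phenyl]-4-{(E)-2-[4-(benzyloxy)phenyl]ethenyl}bicyclo[3.2.1]oct-3-ene-2,8-dione
Product: 13 (1R,5S,6S,7S)-6-(3,5-dihydroxyphenyl)-7-(4-hydroxyphenyl)-4-[(E)-2-(4-hydroxyphenyl)ethenyl]bicyclo[3.2.1]oct-3-ene-2,8-dione
Conditions: BCl3 (8 equiv), C6HMe5 (12 equiv), CH2Cl2, −78 °C; then MeOH–H2O
Reagents that add atoms: none
Why: Lewis-acid ether cleavage in which pentamethylbenzene traps the benzyl cations by Friedel–Crafts alkylation removes all four benzyl groups at low temperature and leaves the alkenes, the enone and the non-enolisable 1,3-dione untouched.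

Compound list
1 | 4-(benzyloxy)benzaldehyde | O=Cc1ccc(OCc2ccccc2)cc1 | starting material
2 | pentane-2,4-dione (acetylacetone) | CC(=O)CC(C)=O | starting material
3 | (1E,6E)-1,7-bis[4-(benzyloxy)phenyl]hepta-1,6-diene-3,5-dione | O=C(/C=C/c1ccc(OCc2ccccc2)cc1)CC(=O)/C=C/c1ccc(OCc2ccccc2)cc1 | intermediate
4 | 3,5-bis(benzyloxy)benzaldehyde | O=Cc1cc(OCc2ccccc2)cc(OCc2ccccc2)c1 | starting material
5 | (1E,6E)-4-{[3,5-bis(benzyloxy)phenyl]methylidene}-1,7-bis[4-(benzyloxy)phenyl]hepta-1,6-diene-3,5-dione | O=C(/C=C/c1ccc(OCc2ccccc2)cc1)C(=Cc1cc(OCc2ccccc2)cc(OCc2ccccc2)c1)C(=O)/C=C/c1ccc(OCc2ccccc2)cc1 | intermediate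
6 | triethylsilyl enol ether of 7 (Et3SiO on C1, C1=C2 double bond, aryl groups trans as in 7; either O-silyl isomer hydrolyses to 7) | CC[Si](CC)(CC)OC1=C(C(=O)/C=C/c2ccc(OCc3ccccc3)cc2)[C@@H](c2cc(OCc3ccccc3)cc(OCc3ccccc3)c2)[C@H](c2ccc(OCc3ccccc3)cc2)C1 | intermediate
7 | (2R,3S,4R)-2-[(2E)-3-[4-(benzyloxy)phenyl]prop-2-enoyl]-3-[3,5-bis(benzyloxy)phenyl]-4-[4-(benzyloxy)phenyl]cyclopentan-1-one (all-trans) | O=C1C[C@@H](c2ccc(OCc3ccccc3)cc2)[C@H](c2cc(OCc3ccccc3)cc(OCc3ccccc3)c2)[C@H]1C(=O)/C=C/c1ccc(OCc2ccccc2)cc1 | intermediate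
8 | bis(trimethylsilyl) dienol ether of 7 (Me3SiO on C1 with C1=C5 in the ring; exocyclic C2=C(OSiMe3)–styryl, silyloxy group on the side of C1) | C[Si](C)(C)OC1=C[C@@H](c2ccc(OCc3ccccc3)cc2)[C@H](c2cc(OCc3ccccc3)cc(OCc3ccccc3)c2)/C1=C(/O[Si](C)(C)C)\C=C\c1ccc(OCc2ccccc2)cc1 | intermediate
9 | (2S,3S,4S,5S)-2-[(2E)-3-[4-(benzyloxy)phenyl]prop-2-enoyl]-3-[3,5-bis(benzyloxy)phenyl]-4-[4-(benzyloxy)phenyl]-5-(2-chloroacetyl)cyclopentan-1-one (2,5-cis diketo form) | O=C1[C@@H](C(=O)CCl)[C@@H](c2ccc(OCc3ccccc3)cc2)[C@H](c2cc(OCc3ccccc3)cc(OCc3ccccc3)c2)[C@H]1C(=O)/C=C/c1ccc(OCc2ccccc2)cc1 | intermediate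
10 | triphenylphosphonium chloride of 9 (Ph3P+ in place of Cl, same configuration) | O=C1[C@@H](C(=O)C[P+](c2ccccc2)(c2ccccc2)c2ccccc2)[C@@H](c2ccc(OCc3ccccc3)cc2)[C@H](c2cc(OCc3ccccc3)cc(OCc3ccccc3)c2)[C@H]1C(=O)/C=C/c1ccc(OCc2ccccc2)cc1.[Cl-] | intermediate
11 | acyl ylide of 10 (Ph3P=CH–C(=O)– on C5, same configuration) | O=C1[C@@H](C(=O)C=P(c2ccccc2)(c2ccccc2)c2ccccc2)[C@@H](c2ccc(OCc3ccccc3)cc2)[C@H](c2cc(OCc3ccccc3)cc(OCc3ccccc3)c2)[C@H]1C(=O)/C=C/c1ccc(OCc2ccccc2)cc1 | intermediate
12 | (1R,5S,6S,7S)-6-[3,5-bis(benzyloxy)phenyl]-7-[4-(benzyloxy)phenyl]-4-{(E)-2-[4-(benzyloxy)phenyl]ethenyl}bicyclo[3.2.1]oct-3-ene-2,8-dione (C7 aryl endo, C6 aryl exo) | O=C1C=C(/C=C/c2ccc(OCc3ccccc3)cc2)[C@H]2C(=O)[C@@H]1[C@@H](c1ccc(OCc3ccccc3)cc1)[C@@H]2c1cc(OCc2ccccc2)cc(OCc2ccccc2)c1 | intermediate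
13 | (1R,5S,6S,7S)-6-(3,5-dihydroxyphenyl)-7-(4-hydroxyphenyl)-4-[(E)-2-(4-hydroxyphenyl)ethenyl]bicyclo[3.2.1]oct-3-ene-2,8-dione | O=C1C=C(/C=C/c2ccc(O)cc2)[C@H]2C(=O)[C@@H]1[C@@H](c1ccc(O)cc1)[C@@H]2c1cc(O)cc(O)c1 | target

Total step count: 6. Longest linear sequence: 6 steps (2 → 13).

Steps most likely to fail

For step 3 (new method), proton loss from the oxyallyl cation may outrun hydride transfer, which would return a cyclopentenone and erase one of the two new stereocentres. The diketonate product may also hold back the Lewis acid so that turnover stalls, and the chiral pocket may discriminate poorly between the two senses of conrotation. The fallback uses known chemistry, sets out from 1 and returns to the route at 7. Horner–Wadsworth–Emmons olefination of 1 with diethyl {2-[methoxy(methyl)amino]-2-oxoethyl}phosphonate (NaH, THF, 0 °C) should give (E)-3-[4-(benzyloxy)phenyl]-N-methoxy-N-methylprop-2-enamide F1. In parallel, rhodium-catalysed asymmetric 1,4-addition of 4-(benzyloxy)phenylboronic acid to cyclopent-2-en-1-one (Rh(acac)(C2H4)2, (S)-BINAP, dioxane–H2O, 100 °C) should give (S)-3-[4-(benzyloxy)phenyl]cyclopentan-1-one F2. Kinetic enolisation away from the aryl-bearing carbon (LDA, TMSCl, THF, −78 °C) should give (S)-{[4-(4-(benzyloxy)phenyl)cyclopent-1-en-1-yl]oxy}trimethylsilane F3, and Saegusa oxidation (Pd(OAc)2, O2, DMSO) should give (R)-4-[4-(benzyloxy)phenyl]cyclopent-2-en-1-one F4. Copper-catalysed 1,4-addition of 3,5-bis(benzyloxy)phenylmagnesium bromide (CuBr·SMe2, THF, −40 °C), anti to the existing aryl group, and C-acylation of the resulting enolate with F1 should then give 7, all of whose stereocentres follow from the first.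

For step 5, the ylide may be quenched by proton transfer from the neighbouring 1,3-diketone, and the stabilised ylide may react too slowly with a carbonyl group that is mostly enolised. O-alkylation of an enol oxygen by the chloromethyl ketone may compete with phosphonium salt formation, and the bridge may close on the wrong face. The fallback sets out from 7 (silylated to 8 as in step 4) and returns at 12. Acylation of 8 with acetyl chloride in place of chloroacetyl chloride should give (2S,3S,4S,5R)-5-acetyl-2-[(2E)-3-[4-(benzyloxy)phenyl]prop-2-enoyl]-3-[3,5-bis(benzyloxy)phenyl]-4-[4-(benzyloxy)phenyl]cyclopentan-1-one F5. Acid-catalysed intramolecular aldol condensation of its methyl ketone with the cinnamoyl carbonyl (TsOH, toluene, reflux, azeotropic removal of water) should then give 12.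

For step 4, silylation may stop at the mono-silyl stage, the acid chloride may attack an oxygen or the central carbon of the diene instead of its terminal carbon, or the diene may be hydrolysed before it is acylated. The fallback sets out from 7 and returns at 9. Compound 7 is converted into its dianion (LDA, 2.3 equiv, THF, −78 → 0 °C), whose terminal carbanion at C5 is acylated by 2-chloro-N-methoxy-N-methylacetamide; the chelated tetrahedral adduct releases the ketone only on work-up. No new compound is made (entry F0).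

Further compounds
F1 | step 3 | (E)-3-[4-(benzyloxy)phenyl]-N-methoxy-N-methylprop-2-enamide | CON(C)C(=O)/C=C/c1ccc(OCc2ccccc2)cc1
F2 | step 3 | (S)-3-[4-(benzyloxy)phenyl]cyclopentan-1-one | O=C1C[C@@H](c2ccc(OCc3ccccc3)cc2)CC1
F3 | step 3 | (S)-{[4-(4-(benzyloxy)phenyl)cyclopent-1-en-1-yl]oxy}trimethylsilane | C[Si](C)(C)OC1=CC[C@H](c2ccc(OCc3ccccc3)cc2)C1
F4 | step 3 | (R)-4-[4-(benzyloxy)phenyl]cyclopent-2-en-1-one | O=C1C[C@@H](c2ccc(OCc3ccccc3)cc2)C=C1
F5 | step 5 | (2S,3S,4S,5R)-5-acetyl-2-[(2E)-3-[4-(benzyloxy)phenyl]prop-2-enoyl]-3-[3,5-bis(benzyloxy)phenyl]-4-[4-(benzyloxy)phenyl]cyclopentan-1-one (2,5-cis diketo form) | O=C1[C@@H](C(C)=O)[C@@H](c2ccc(OCc3ccccc3)cc2)[C@H](c2cc(OCc3ccccc3)cc(OCc3ccccc3)c2)[C@H]1C(=O)/C=C/c1ccc(OCc2ccccc2)cc1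
F0 | step 4 | none | none
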